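## The problem

Bis-5,5-nortrachelogenin (26) consists of two identical 3-hydroxy-3,4-bis(arylmethyl)-γ-butyrolactones that share no ring atoms; they are joined only by a biaryl bond between the C5 carbons of the two guaiacyl rings whose CH2 groups sit on lactone carbons C4 and C4'. The biaryl has one ortho oxygen on each ring, rotates freely and adds no stereo-element, so the stereochemical task is four centres in two pairs: a quaternary carbinol C3 and a tertiary C4, both R, with the two arylmethyl groups trans on the ring and the hydroxyl cis to the C4 arm. The two pairs are insulated from each other by the biaryl spacer, so the same absolute sense must be delivered to each half independently; an error in one half gives a diastereomer, not the enantiomer. Within a half, C3 and C4 are neighbours, so either one controls the other or both are set together from a third, disposable centre. The four guaiacol-type phenols are oxidation-prone and the tertiary α-hydroxy lactone is opened by base, so these oxygens should stay masked until a final neutral unmasking; C4 is configurationally safe in the lactone but enolisable whenever C5 is at the aldehyde level. The enabling feature is in each lactone ring (O1, C2, C3, C4, C5): the C3–C4 bond joins a quaternary carbon carrying an oxygen and the carboxyl carbon C2 to a tertiary carbon carrying the one-carbon unit C5 and the CH2 arm of the biaryl. If C5 is drawn as the inner carbon of a propenyl group, C2–C3–C4–C5=C is a 2-alkoxy-4-enoic acid, the product pattern of an ester-enolate [3,3]-rearrangement.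

## Retrosynthesis

**26 ⇒ 25 (six O–benzyl bonds).** All four phenols and both tertiary hydroxyls are taken back to benzyl ethers in hexa-O-benzyl bis-lactone 25. A single neutral hydrogenolysis then ends the synthesis, and the C3 oxygen is carried as an ether that can chelate lithium in the key step. Silyl or acyl protection of the C3 oxygen would not chelate as well or would not survive the enolisation.

**25 ⇒ 23 ⇒ 20 (C5–O1 bonds and the oxidation level of C5).** Each lactone is opened to a γ-hydroxy acid and C5 is traced back through the aldehyde (held as bis-lactol 23) to the inner carbon of an (E)-propenyl group in bis-acid 20. The alkene is a robust masked hydroxymethyl group that needs no protecting group and is exactly what a Claisen rearrangement leaves behind. The forward reactions must cleave two alkenes in the presence of six electron-rich arenes and must not epimerise C4 at the aldehyde stage.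

**20 ⇒ 16 (both C3–C4 bonds, the key disconnection).** Cutting C3–C4 in each half by a retro-Ireland–Claisen gives bis-ester 16, the bis[(R,Z)-allylic ester] of a 2-benzyloxy-3-arylpropanoic acid. The neighbouring cuts (C3–CH2 of ring A, C4–CH2 of the biaryl, C3–O) each create one stereocentre per half and leave the other to a separate step. This cut creates both at once and takes its stereochemical information from one carbinol centre that is destroyed in the process. The precursor has no contiguous stereocentres and its ester α-carbons need not be defined. The forward reaction requires complete double enolisation, one enolate geometry, a chair transition state and a geometrically pure (Z)-alkene.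

**16 ⇒ 8 + 15 (two ester C–O bonds).** The bis-ester is split into the C2-symmetric bis-(Z)-allylic alcohol 8 and two equivalents of racemic acid 15. This is the convergent point of the route; an esterification that leaves the carbinol C–O bond alone is all that is needed.

**8 ⇒ 7 ⇒ 5 + 6 (alkene geometry, then two C(sp3)–C(sp) bonds).** The (Z)-alkenes come from the alkynes of bis-propargylic diol 7 by semihydrogenation, the most dependable way to a pure (Z)-allylic alcohol. Diyne 7 is cut at both benzylic CH2–alkyne bonds into bis(benzyl bromide) 5 and two molecules of commercial (R)-but-3-yn-2-ol 6, one for each arm. Alkynol 6 supplies the only stereochemical information of the whole synthesis.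

**5 ⇒ 4 ⇒ 3 ⇒ 2 ⇒ 1 (functional-group changes, then the biaryl bond).** The bromide goes back through diol 4 and dialdehyde 3 to dehydrodivanillin 2, whose biaryl bond is made first by oxidative coupling of two molecules of vanillin 1. The free ortho position of vanillin is the only site open to coupling, so the dimerisation needs no directing group and the symmetry is built in from step 1.

**15 ⇒ 14 ⇒ 11 + 12; 11 ⇒ 10 ⇒ 9.** The acid comes from ester 14, cut at the Cα–CH2 bond into benzylic bromide 11 and methyl 2-(benzyloxy)acetate 12 (through its lithium enolate 13). Bromide 11 derives from commercial 4-(benzyloxy)-3-methoxybenzaldehyde 9 via alcohol 10. No stereocontrol is asked for here.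

## Roads not taken

**Alternative 1: two-directional benzylation of a bis(α-hydroxy lactone).** The cut is the C3–CH2(ring A) bond in each half. The bis(3-hydroxy-4-arylmethyl lactone) A2 would be converted with LiN(SiMe3)2 into its tetra-anion (an alkoxide–enolate in each ring) and C-benzylated twice with bromide 11, anti to the C4 arm, to give tetra-O-benzyl bis-nortrachelogenin A1; one hydrogenolysis then gives 26.
- Merits: the endgame is one step instead of three, there is no oxidative cleavage and no aldehyde stage at C5, and the ring-A unit is used directly as 11. On step economy after the key step this road is better than the chosen one.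
- Weak points: A2 must itself be made with both C4 centres defined, so only half of the stereochemical problem is solved. The key step is a quaternary-centre-forming SN2 reaction on a poorly soluble tetra-anion, with O-alkylation and mono-alkylation as competitors. Its facial selectivity rests on one flexible CH2Ar substituent next to a nearly flat five-membered enolate, and it has to succeed at two sites in the same molecule.
- Comparison: the chosen plan pays two extra endgame steps. In return both centres of each half come from one suprafacial event, and the position of the alkoxy group is decided by a lithium chelate, not by face selection on a ring.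

**Alternative 2: stereoretentive double Baeyer–Villiger.** The cut is the C3–O bond. The bis(3-acetyl lactone) A4 would be oxidised with buffered CF3CO3H so that the quaternary C3 carbons migrate with retention, giving di-O-acetate A3; acetate removal and hydrogenolysis follow.
- Merits: retention in the migration is dependable, and the quaternary carbon would be built beforehand by alkylation of a soft, stabilised β-dicarbonyl enolate. That is an easier C–C bond formation than any in the chosen route.
- Weak points: the migrating carbon carries the lactone carbonyl and is electron-poor, so migration is slow and needs a strong peracid, while the molecule holds six alkoxy-activated arenes that such a peracid can hydroxylate. The β-keto lactone is prone to deacylative cleavage. The acetates must then be removed with base in the presence of two lactones. C4 still has to be set elsewhere.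
- Comparison: this road adds steps to Alternative 1 to reach the same oxygenation. The chosen plan avoids electrophilic oxidants on the electron-rich arenes apart from the mild, alkene-selective Lemieux–Johnson cleavage.

**Alternative 3: Fráter–Seebach union of two malates with the biaryl.** The cut is the C4–CH2(biaryl) bond in each half. Two alkoxide–enolates of dimethyl (R)-malate A6 would displace both bromides of 5 to give tetramethyl bis[(2R,3S)-3-(arylmethyl)malate] A5, with the new bonds anti to the hydroxyls.
- Merits: the chiral source is cheaper than 6, and the alkylation type is reliably anti-selective. The route shares bis-bromide 5 with the chosen one and needs no alkyne chemistry. Counted through to 26 it is likely about three steps shorter overall and one shorter in the longest line. On cost and on the track record of each individual reaction type it is at least as good as the chosen plan.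
- Weak points: A5 fixes only C4. The two ester groups of each malate unit must then be told apart and the one remote from the hydroxyl reduced, against the innate preference of hydroxyl-directed reductions. This costs about three operations before A2 is reached. The C3 quaternary centre then has to be made by the polyanion benzylation of Alternative 1 (to A1), so the two centres of each half come from two separate diastereoselective steps, each run twice on one molecule.
- Comparison: the chosen plan has more steps and a dearer chiral source. It sets against that a single stereo-determining operation with pericyclic fidelity, no ester differentiation, and a convergent union by simple esterification.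

Key step: step 12

Remark on the chemistry: the ester α-carbons of 14, 15 and 16 are carried as stereoisomer mixtures because step 12 planarises them, and lactol 23 is carried as a mixture of C5 anomers.

## Route

Step 1
Reactants: 1 vanillin (2 equiv)
Product: 2 dehydrodivanillin (6,6'-dihydroxy-5,5'-dimethoxybiphenyl-3,3'-dicarbaldehyde)
Conditions: FeSO4·7H2O (cat.), Na2S2O8, H2O, 50 °C
Reagents that add atoms: vanillin, COc1cc(C=O)ccc1O (the second molecule of 1, joined to the first through the new biaryl bond)
Why: Oxidative phenol coupling of two molecules of vanillin; the phenoxyl radical is blocked para by the formyl group and at one ortho position by methoxy, so C–C coupling occurs at the free ortho carbon of each partner, and the dimer precipitates from water, which limits over-oxidation.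

Step 2
Reactants: 2 dehydrodivanillin
Product: 3 6,6'-bis(benzyloxy)-5,5'-dimethoxybiphenyl-3,3'-dicarbaldehyde
Conditions: BnBr (2.4 equiv), K2CO3, DMF, 60 °C
Reagents that add atoms: benzyl bromide, BrCc1ccccc1
Why: Williamson ether synthesis at both phenols; the para-formyl phenols are acidic enough for carbonate, and DMF dissolves the dimer and drives alkylation of the flanked phenolates.

Step 3
Reactants: 3 6,6'-bis(benzyloxy)-5,5'-dimethoxybiphenyl-3,3'-dicarbaldehyde
Product: 4 [6,6'-bis(benzyloxy)-5,5'-dimethoxybiphenyl-3,3'-diyl]dimethanol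
Conditions: NaBH4, THF/MeOH, 0 °C
Reagents that add atoms: none
Why: Borohydride reduction of aryl aldehydes to benzylic alcohols; the ethers are inert.

Step 4
Reactants: 4 [6,6'-bis(benzyloxy)-5,5'-dimethoxybiphenyl-3,3'-diyl]dimethanol
Product: 5 2,2'-bis(benzyloxy)-5,5'-bis(bromomethyl)-3,3'-dimethoxybiphenyl
Conditions: PBr3, CH2Cl2, 0 °C
Reagents that add atoms: phosphorus tribromide, BrP(Br)Br
Why: Bromination of benzylic alcohols through phosphite esters; the para-alkoxybenzyl bromide is labile and should be used at once without chromatography.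

Step 5
Reactants: 5 2,2'-bis(benzyloxy)-5,5'-bis(bromomethyl)-3,3'-dimethoxybiphenyl; 6 (R)-but-3-yn-2-ol (2.4 equiv)
Product: 7 (2R,2'R)-5,5'-[6,6'-bis(benzyloxy)-5,5'-dimethoxybiphenyl-3,3'-diyl]bis(pent-3-yn-2-ol)
Conditions: CuI, Cs2CO3, NaI, MeCN, rt to 40 °C
Reagents that add atoms: (R)-but-3-yn-2-ol, C[C@@H](O)C#C (the second molecule of 6, which alkynylates the second bromomethyl group)
Why: Copper-promoted coupling of a terminal alkyne with a benzylic halide (alkylation of the copper acetylide, assisted by bromide–iodide exchange), run at both bromomethyl groups with one molecule of 6 each; the carbinol centre of 6 takes no part and keeps its R configuration, and the mild carbonate base should leave the free hydroxyl unalkylated.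

Step 6
Reactants: 7 (2R,2'R)-5,5'-[6,6'-bis(benzyloxy)-5,5'-dimethoxybiphenyl-3,3'-diyl]bis(pent-3-yn-2-ol)
Product: 8 (2R,3Z,2'R,3'Z)-5,5'-[6,6'-bis(benzyloxy)-5,5'-dimethoxybiphenyl-3,3'-diyl]bis(pent-3-en-2-ol)
Conditions: H2 (1 atm), Pd/CaCO3 poisoned with Pb(OAc)2 (Lindlar catalyst), quinoline, EtOAc, rt
Reagents that add atoms: none
Why: Lindlar semihydrogenation; syn delivery of H2 on the poisoned surface gives the (Z)-alkenes and stops there, and the benzyl ethers are not cleaved under these conditions.

Step 7
Reactants: 9 4-(benzyloxy)-3-methoxybenzaldehyde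
Product: 10 [4-(benzyloxy)-3-methoxyphenyl]methanol
Conditions: NaBH4, THF/MeOH, 0 °C
Reagents that add atoms: none
Why: Borohydride reduction of an aryl aldehyde.

Step 8
Reactants: 10 [4-(benzyloxy)-3-methoxyphenyl]methanol
Product: 11 1-(benzyloxy)-4-(bromomethyl)-2-methoxybenzene
Conditions: PBr3, CH2Cl2, 0 °C
Reagents that add atoms: phosphorus tribromide, BrP(Br)Br
Why: Bromination of a benzylic alcohol as in step 4; the bromide is used crude.

Step 9
Reactants: 12 methyl 2-(benzyloxy)acetate; 11 1-(benzyloxy)-4-(bromomethyl)-2-methoxybenzene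
Product: 14 methyl 2-(benzyloxy)-3-[4-(benzyloxy)-3-methoxyphenyl]propanoate (racemic), via lithium enolate 13 (not isolated)
Conditions: LiN(SiMe3)2, THF, −78 °C; then 11, DMPU, −78 to −20 °C
Reagents that add atoms: lithium bis(trimethylsilyl)amide, [Li]N([Si](C)(C)C)[Si](C)(C)C (lithium only, present in intermediate 13 and absent from 14)
Why: Alkylation of a glycolate ester enolate with a reactive benzylic bromide (SN2); low temperature and the polar cosolvent favour alkylation over Claisen self-condensation, and the new centre is racemic by design.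

Step 10
Reactants: 14 methyl 2-(benzyloxy)-3-[4-(benzyloxy)-3-methoxyphenyl]propanoate (racemic)
Product: 15 2-(benzyloxy)-3-[4-(benzyloxy)-3-methoxyphenyl]propanoic acid (racemic)
Conditions: LiOH·H2O, THF/MeOH/H2O, rt; then 1 M HCl
Reagents that add atoms: lithium hydroxide, [Li+].[OH-] (its oxygen becomes a carboxyl oxygen)
Why: Ester saponification by acyl substitution; the benzyl ethers are stable and the α-centre need not be preserved.

Step 11
Reactants: 8 (2R,3Z,2'R,3'Z)-5,5'-[6,6'-bis(benzyloxy)-5,5'-dimethoxybiphenyl-3,3'-diyl]bis(pent-3-en-2-ol); 15 2-(benzyloxy)-3-[4-(benzyloxy)-3-methoxyphenyl]propanoic acid (racemic, 2.4 equiv)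
Product: 16 core bis-ester: [6,6'-bis(benzyloxy)-5,5'-dimethoxybiphenyl-3,3'-diyl]bis[(2R,3Z)-pent-3-ene-5,2-diyl] bis{2-(benzyloxy)-3-[4-(benzyloxy)-3-methoxyphenyl]propanoate} (ester α-carbons unassigned)
Conditions: EDC·HCl, DMAP, CH2Cl2, 0 °C to rt
Reagents that add atoms: none
Why: Steglich esterification; acylation occurs at oxygen, so the (R)-carbinol centres and the (Z)-alkenes are untouched, and the mixture of α-epimers is harmless because step 12 enolises that carbon.

Step 12
Reactants: 16 core bis-ester
Product: 20 bis-acid: two (2R,3R,4E)-2-(benzyloxy)-2-[4-(benzyloxy)-3-methoxybenzyl]hex-4-enoic acid units joined through their C3–CH2 groups to C3 and C3' of the 6,6'-bis(benzyloxy)-5,5'-dimethoxybiphenyl core, via dilithium bis-enolate 17 (not isolated), via bis(silyl ketene acetal) 18 (not isolated), via bis(trimethylsilyl ester) 19 (not isolated)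
Conditions: LiN(iPr)2 (5 equiv), THF, −78 °C; Me3SiCl, Et3N, −78 °C to rt, then 50 °C; 1 M HCl
Reagents that add atoms: lithium diisopropylamide, [Li]N(C(C)C)C(C)C (lithium only, in 17); chlorotrimethylsilane, C[Si](C)(C)Cl (silicon only, in 18 and 19, lost on work-up; no reagent atom remains in 20)
Why: This is an Ireland–Claisen rearrangement run in two directions: LiN(iPr)2 removes the α-hydrogen of each ester while lithium is chelated between the enolate oxygen and the benzyloxy oxygen, so a single enolate geometry forms (OLi cis to OBn, arylmethyl cis to the allylic oxygen) and silylation fixes it as the (Z)-ketene acetal 18. On warming, each arm undergoes a concerted suprafacial [3,3]-shift through a chair transition state that forms the C3–C4 bond (lactone numbering) and moves the alkene into an (E)-propenyl group; no ring closes. The closest known reaction type is the chelation-controlled Ireland–Claisen rearrangement of allylic α-alkoxy esters (glycolates and lactates) of secondary (Z)-allylic alcohols with 1,3-chirality transfer. C4 is controlled by the (R)-carbinol centre together with the (Z)-alkene: the carbinol methyl must sit equatorial, because the other chair would place it 1,3-diaxial to the axial CH2 arm, and this fixes the face of the allyl unit and gives R at C4. C3 is controlled by the enolate geometry within the same chair: the ring-A arylmethyl group is axial and the benzyloxy group equatorial, which gives R at C3 with the two arylmethyl groups trans and the benzyloxy group cis to the core arm in the later lactone. The step needs complete double enolisation (excess base), one enolate geometry (THF without lithium-sequestering cosolvents, so that the chelate persists) and chair over boat (secured by the acyclic (Z)-allyl unit). The two arms are insulated by the biaryl and both carbinols are R, so each rearranges independently in the same sense, and the original α-epimer mixture converges because that centre is planar in 17 and 18. Acidic work-up hydrolyses silyl ester 19 to acid 20.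

Step 13
Reactants: 20 bis-acid
Product: 23 bis-lactol: two (3R,4S)-3-(benzyloxy)-3-[4-(benzyloxy)-3-methoxybenzyl]-5-hydroxydihydrofuran-2(3H)-one rings joined through their C4–CH2 groups to the core (C5 anomers unassigned; spatial arrangement at C3 and C4 as in 20), via bis-diol 21 (not isolated), via bis(4-oxo acid) 22 (not isolated)
Conditions: OsO4 (cat.), NaIO4, 2,6-lutidine, dioxane/H2O, rt
Reagents that add atoms: osmium tetroxide, O=[Os](=O)(=O)=O (delivers one oxygen to each alkene carbon); sodium periodate, [Na+].[O-]I(=O)(=O)=O (terminal oxidant that regenerates it)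
Why: Lemieux–Johnson oxidation: catalytic dihydroxylation and periodate glycol cleavage remove the outer two carbons of each propenyl group as acetaldehyde, and the alkenes are far more reactive than the arenes. The lutidine buffer keeps the carboxyl group ionised so it does not acylate the diol before cleavage. The γ-oxo acid 22 closes to lactol 23 by ring–chain tautomerism, which shields the now enolisable C4.

Step 14
Reactants: 23 bis-lactol
Product: 25 hexa-O-benzyl bis-5,5-nortrachelogenin ((3R,4R,3'R,4'R) bis-lactone), via bis(4-hydroxy acid) 24 (not isolated)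
Conditions: NaBH4, THF/MeOH, 0 °C; then 1 M HCl, rt
Reagents that add atoms: none
Why: Borohydride reduces the open-chain aldehyde tautomer of the lactol (reduction of a pseudo-acid), and the γ-hydroxy acid 24 lactonises on acidification; reduction at 0 °C is expected to outrun enolisation, so C4 is retained, and C3 is quaternary.

Step 15
Reactants: 25 hexa-O-benzyl bis-5,5-nortrachelogenin
Product: 26 bis-5,5-nortrachelogenin
Conditions: H2 (1 atm), Pd(OH)2/C, EtOAc/MeOH, rt
Reagents that add atoms: none
Why: Catalytic hydrogenolysis of four aryl and two tertiary alkyl benzyl ethers; the lactones and the non-benzylic C–O bonds are inert and no stereocentre is touched.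

## Compound list

1 | vanillin | COc1cc(C=O)ccc1O | starting material
2 | dehydrodivanillin (6,6'-dihydroxy-5,5'-dimethoxybiphenyl-3,3'-dicarbaldehyde) | COc1cc(C=O)cc(c1O)-c1cc(C=O)cc(OC)c1O | intermediate
3 | 6,6'-bis(benzyloxy)-5,5'-dimethoxybiphenyl-3,3'-dicarbaldehyde | COc1cc(C=O)cc(c1OCc1ccccc1)-c1cc(C=O)cc(OC)c1OCc1ccccc1 | intermediate
4 | [6,6'-bis(benzyloxy)-5,5'-dimethoxybiphenyl-3,3'-diyl]dimethanol | COc1cc(CO)cc(c1OCc1ccccc1)-c1cc(CO)cc(OC)c1OCc1ccccc1 | intermediate
5 | 2,2'-bis(benzyloxy)-5,5'-bis(bromomethyl)-3,3'-dimethoxybiphenyl | COc1cc(CBr)cc(c1OCc1ccccc1)-c1cc(CBr)cc(OC)c1OCc1ccccc1 | intermediate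
6 | (R)-but-3-yn-2-ol | C[C@@H](O)C#C | starting material
7 | (2R,2'R)-5,5'-[6,6'-bis(benzyloxy)-5,5'-dimethoxybiphenyl-3,3'-diyl]bis(pent-3-yn-2-ol) | C[C@@H](O)C#CCc1cc(OC)c(OCc2ccccc2)c(c1)-c1cc(CC#C[C@@H](C)O)cc(OC)c1OCc1ccccc1 | intermediate
8 | (2R,3Z,2'R,3'Z)-5,5'-[6,6'-bis(benzyloxy)-5,5'-dimethoxybiphenyl-3,3'-diyl]bis(pent-3-en-2-ol) | C[C@@H](O)/C=C\Cc1cc(OC)c(OCc2ccccc2)c(c1)-c1cc(C/C=C\[C@@H](C)O)cc(OC)c1OCc1ccccc1 | intermediate
9 | 4-(benzyloxy)-3-methoxybenzaldehyde | COc1cc(C=O)ccc1OCc1ccccc1 | starting material
10 | [4-(benzyloxy)-3-methoxyphenyl]methanol | COc1cc(CO)ccc1OCc1ccccc1 | intermediate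
11 | 1-(benzyloxy)-4-(bromomethyl)-2-methoxybenzene | COc1cc(CBr)ccc1OCc1ccccc1 | intermediate
12 | methyl 2-(benzyloxy)acetate | COC(=O)COCc1ccccc1 | starting material
13 | lithium enolate of 12 (OLi and OBn cis, chelated) | [Li]O/C(OC)=C\OCc1ccccc1 | intermediate
14 | methyl 2-(benzyloxy)-3-[4-(benzyloxy)-3-methoxyphenyl]propanoate (racemic) | COC(=O)C(Cc1ccc(OCc2ccccc2)c(OC)c1)OCc1ccccc1 | intermediate
15 | 2-(benzyloxy)-3-[4-(benzyloxy)-3-methoxyphenyl]propanoic acid (racemic) | OC(=O)C(Cc1ccc(OCc2ccccc2)c(OC)c1)OCc1ccccc1 | intermediate
16 | core bis-ester; both carbinol carbons R, both alkenes Z, ester α-carbons unassigned | COc1cc(CC(OCc2ccccc2)C(=O)O[C@H](C)/C=C\Cc2cc(OC)c(OCc3ccccc3)c(c2)-c2cc(C/C=C\[C@@H](C)OC(=O)C(Cc3ccc(OCc4ccccc4)c(OC)c3)OCc3ccccc3)cc(OC)c2OCc2ccccc2)ccc1OCc1ccccc1 | intermediate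
17 | dilithium bis-enolate of 16 (OLi cis to OBn in each arm) | COc1cc(C/C(OCc2ccccc2)=C(/O[Li])O[C@H](C)/C=C\Cc2cc(OC)c(OCc3ccccc3)c(c2)-c2cc(C/C=C\[C@@H](C)O/C(O[Li])=C(\Cc3ccc(OCc4ccccc4)c(OC)c3)OCc3ccccc3)cc(OC)c2OCc2ccccc2)ccc1OCc1ccccc1 | intermediate
18 | bis[(Z)-trimethylsilyl ketene acetal] of 16 (OSiMe3 cis to OBn, arylmethyl cis to the allylic oxygen) | COc1cc(C/C(OCc2ccccc2)=C(/O[Si](C)(C)C)O[C@H](C)/C=C\Cc2cc(OC)c(OCc3ccccc3)c(c2)-c2cc(C/C=C\[C@@H](C)O/C(O[Si](C)(C)C)=C(\Cc3ccc(OCc4ccccc4)c(OC)c3)OCc3ccccc3)cc(OC)c2OCc2ccccc2)ccc1OCc1ccccc1 | intermediate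
19 | bis(trimethylsilyl ester) of 20 | COc1cc(C[C@](OCc2ccccc2)(C(=O)O[Si](C)(C)C)[C@@H](/C=C/C)Cc2cc(OC)c(OCc3ccccc3)c(c2)-c2cc(C[C@H](/C=C/C)[C@@](OCc3ccccc3)(C(=O)O[Si](C)(C)C)Cc3ccc(OCc4ccccc4)c(OC)c3)cc(OC)c2OCc2ccccc2)ccc1OCc1ccccc1 | intermediate
20 | bis-acid, (2R,3R,4E) in each 2-benzyloxy-2,3-bis(arylmethyl)hex-4-enoic acid unit | COc1cc(C[C@](OCc2ccccc2)(C(=O)O)[C@@H](/C=C/C)Cc2cc(OC)c(OCc3ccccc3)c(c2)-c2cc(C[C@H](/C=C/C)[C@@](OCc3ccccc3)(C(=O)O)Cc3ccc(OCc4ccccc4)c(OC)c3)cc(OC)c2OCc2ccccc2)ccc1OCc1ccccc1 | intermediate
21 | bis-diol, (2R,3R)-4,5-dihydroxyhexanoic acid units (C4 and C5 unassigned) | COc1cc(C[C@](OCc2ccccc2)(C(=O)O)[C@@H](C(O)C(C)O)Cc2cc(OC)c(OCc3ccccc3)c(c2)-c2cc(C[C@H](C(O)C(C)O)[C@@](OCc3ccccc3)(C(=O)O)Cc3ccc(OCc4ccccc4)c(OC)c3)cc(OC)c2OCc2ccccc2)ccc1OCc1ccccc1 | intermediate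
22 | bis(4-oxo acid), (2R,3S)-2-benzyloxy-2,3-bis(arylmethyl)-4-oxobutanoic acid units | COc1cc(C[C@](OCc2ccccc2)(C(=O)O)[C@@H](C=O)Cc2cc(OC)c(OCc3ccccc3)c(c2)-c2cc(C[C@H](C=O)[C@@](OCc3ccccc3)(C(=O)O)Cc3ccc(OCc4ccccc4)c(OC)c3)cc(OC)c2OCc2ccccc2)ccc1OCc1ccccc1 | intermediate
23 | bis-lactol, (3R,4S)-3-benzyloxy-5-hydroxy lactone rings (C5 unassigned) | COc1cc(C[C@]2(OCc3ccccc3)C(=O)OC(O)[C@H]2Cc2cc(OC)c(OCc3ccccc3)c(c2)-c2cc(C[C@@H]4C(O)OC(=O)[C@@]4(OCc5ccccc5)Cc4ccc(OCc5ccccc5)c(OC)c4)cc(OC)c2OCc2ccccc2)ccc1OCc1ccccc1 | intermediate
24 | bis(4-hydroxy acid), (2R,3R)-2-benzyloxy-2,3-bis(arylmethyl)-4-hydroxybutanoic acid units | COc1cc(C[C@](OCc2ccccc2)(C(=O)O)[C@@H](CO)Cc2cc(OC)c(OCc3ccccc3)c(c2)-c2cc(C[C@H](CO)[C@@](OCc3ccccc3)(C(=O)O)Cc3ccc(OCc4ccccc4)c(OC)c3)cc(OC)c2OCc2ccccc2)ccc1OCc1ccccc1 | intermediate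
25 | hexa-O-benzyl bis-5,5-nortrachelogenin, (3R,4R,3'R,4'R) | COc1cc(C[C@]2(OCc3ccccc3)C(=O)OC[C@H]2Cc2cc(OC)c(OCc3ccccc3)c(c2)-c2cc(C[C@@H]4COC(=O)[C@@]4(OCc5ccccc5)Cc4ccc(OCc5ccccc5)c(OC)c4)cc(OC)c2OCc2ccccc2)ccc1OCc1ccccc1 | intermediate
26 | bis-5,5-nortrachelogenin, (3R,4R,3'R,4'R) | COc1cc(C[C@]2(O)C(=O)OC[C@H]2Cc2cc(OC)c(O)c(-c3cc(C[C@@H]4COC(=O)[C@@]4(O)Cc4ccc(O)c(OC)c4)cc(OC)c3O)c2)ccc1O | target

## Step count and points of risk

Total: 15 steps. Longest linear sequence: 11 steps (vanillin 1 to 26 through steps 1–6 and 11–15); the acid branch (steps 7–10) has four steps.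

**Step 12 (key step).** The risks are incomplete deprotonation at one of the two hindered tertiary α-positions, partial loss of chelation during enolisation (which would erode the configuration at C3), and a slow rearrangement of the fully substituted ketene acetal against the axial CH2 arm, which gives time for C-silylation or fragmentation of the enolate. The fallback moves the quaternary centre out of the rearrangement. It sets out from 8, which is esterified (EDC·HCl, DMAP) with commercial 2-(benzyloxy)acetic acid to the bis(benzyloxyacetate) F1. The same LiN(iPr)2/Me3SiCl sequence, now a glycolate Ireland–Claisen rearrangement through a less hindered ketene acetal, should give the bis[(2R,3R,4E)-2-(benzyloxy)-3-(arylmethyl)hex-4-enoic acid] F2 with C4 already set. Lemieux–Johnson cleavage gives the bis-lactol F3, and NaBH4 reduction with acid lactonisation gives the bis(3-benzyloxy lactone) F4. Its lithium enolate (LiN(SiMe3)2, THF, −78 °C) is then benzylated with bromide 11 on the face opposite the C4 arm, which comes back to the route at 25.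

**Step 5.** The risks are base-induced isomerisation of the benzyl alkyne to an allene, O-alkylation of the free carbinol by the very reactive bromide, oxidative homocoupling of the alkyne, and an incomplete second coupling. The fallback builds the (Z)-alkene before the C–C bond and sets out from 6 and 5. Alcohol 6 is silylated (t-BuMe2SiCl, imidazole) to the (R)-silyl ether F5 and iodinated at the alkyne terminus (N-iodosuccinimide, AgNO3 cat.) to the (R)-iodoalkyne F6. Reduction with diimide (2-nitrobenzenesulfonyl hydrazide, Et3N) gives the (R,Z)-vinyl iodide F7. Bromide 5 is converted with Zn dust and LiCl in THF into the bis(benzylzinc bromide) F8. Negishi coupling of F8 with F7 under Pd(PPh3)4 retains the alkene geometry and gives the bis(silyl ether) F9, and Bu4NF returns to the route at 8, bypassing 7 and step 6.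

**Step 9.** The risk is self-condensation of the glycolate enolate, or decay of the labile bromide, outrunning the alkylation. The fallback replaces the alkylation by an aldol addition followed by deoxygenation and sets out from 12 and 9. Enolate 13 is added to aldehyde 9 at −78 °C to give the β-hydroxy ester F10 as a diastereomer mixture. Ionic hydrogenation of its para-alkoxybenzylic alcohol (Et3SiH, CF3CO2H, CH2Cl2, 0 °C) comes back at 14 and makes steps 7 and 8 unnecessary.

**Step 13.** The risks are acylation of the intermediate diol by the neighbouring carboxyl group, which would block glycol cleavage, and enolisation of the open-chain aldehyde, which would epimerise C4. The fallback never lets the aldehyde accumulate. It sets out from 20: ozonolysis (O3, CH2Cl2/MeOH, −78 °C, with Sudan Red 7B as end-point indicator to spare the arenes) is followed in the same flask by NaBH4. This gives hydroxy acid 24, which lactonises on acidification, coming back at 25.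

**Step 15.** The risk is slow hydrogenolysis of the two hindered tertiary benzyl ethers after the aryl ethers have gone, so that the reaction stalls at partly protected material. The fallback uses Lewis-acid debenzylation: from 25, BCl3 with pentamethylbenzene as cation scavenger (CH2Cl2, −78 °C) cleaves aryl and alkyl benzyl ethers without hydrogen and without touching the methyl ethers, arriving at 26.

## Further compounds

F1 | step 12 | bis(benzyloxyacetate) of diol 8 | O=C(COCc1ccccc1)O[C@H](C)/C=C\Cc1cc(OC)c(OCc2ccccc2)c(c1)-c1cc(C/C=C\[C@@H](C)OC(=O)COCc2ccccc2)cc(OC)c1OCc1ccccc1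
F2 | step 12 | bis[(2R,3R,4E)-2-(benzyloxy)-3-(arylmethyl)hex-4-enoic acid] on the biaryl core | OC(=O)[C@H](OCc1ccccc1)[C@@H](/C=C/C)Cc1cc(OC)c(OCc2ccccc2)c(c1)-c1cc(C[C@H](/C=C/C)[C@@H](OCc2ccccc2)C(=O)O)cc(OC)c1OCc1ccccc1
F3 | step 12 | bis-lactol, 3-benzyloxy-5-hydroxy-4-(arylmethyl) lactone rings on the biaryl core (C5 unassigned) | O=C1OC(O)[C@@H](Cc2cc(OC)c(OCc3ccccc3)c(c2)-c2cc(C[C@@H]3C(O)OC(=O)[C@@H]3OCc3ccccc3)cc(OC)c2OCc2ccccc2)[C@H]1OCc1ccccc1
F4 | step 12 | bis[(3R,4R)-3-(benzyloxy)-4-(arylmethyl)dihydrofuran-2(3H)-one] on the biaryl core | O=C1OC[C@@H](Cc2cc(OC)c(OCc3ccccc3)c(c2)-c2cc(C[C@@H]3COC(=O)[C@@H]3OCc3ccccc3)cc(OC)c2OCc2ccccc2)[C@H]1OCc1ccccc1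
F5 | step 5 | (R)-(but-3-yn-2-yloxy)(tert-butyl)dimethylsilane | C[C@@H](O[Si](C)(C)C(C)(C)C)C#C
F6 | step 5 | (R)-tert-butyl[(4-iodobut-3-yn-2-yl)oxy]dimethylsilane | C[C@@H](O[Si](C)(C)C(C)(C)C)C#CI
F7 | step 5 | (R,Z)-tert-butyl[(4-iodobut-3-en-2-yl)oxy]dimethylsilane | C[C@@H](O[Si](C)(C)C(C)(C)C)/C=C\I
F8 | step 5 | bis(benzylzinc bromide) from 5 | COc1cc(C[Zn]Br)cc(c1OCc1ccccc1)-c1cc(C[Zn]Br)cc(OC)c1OCc1ccccc1
F9 | step 5 | bis(tert-butyldimethylsilyl ether) of 8 | C[C@@H](O[Si](C)(C)C(C)(C)C)/C=C\Cc1cc(OC)c(OCc2ccccc2)c(c1)-c1cc(C/C=C\[C@@H](C)O[Si](C)(C)C(C)(C)C)cc(OC)c1OCc1ccccc1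
F10 | step 9 | methyl 2-(benzyloxy)-3-[4-(benzyloxy)-3-methoxyphenyl]-3-hydroxypropanoate (diastereomer mixture) | COC(=O)C(OCc1ccccc1)C(O)c1ccc(OCc2ccccc2)c(OC)c1
F0 | step 13 | none | none
F0 | step 15 | none | none
A1 | alternative 1 | tetra-O-benzyl bis-5,5-nortrachelogenin | COc1cc(C[C@]2(O)C(=O)OC[C@H]2Cc2cc(OC)c(OCc3ccccc3)c(-c3cc(C[C@@H]4COC(=O)[C@@]4(O)Cc4ccc(OCc5ccccc5)c(OC)c4)cc(OC)c3OCc3ccccc3)c2)ccc1OCc1ccccc1
A2 | alternative 1 | bis(3-hydroxy-4-arylmethyl lactone) on the biaryl core (C3 unassigned, it is enolised) | OC1C(=O)OC[C@H]1Cc1cc(OC)c(OCc2ccccc2)c(c1)-c1cc(C[C@@H]2COC(=O)C2O)cc(OC)c1OCc1ccccc1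
A3 | alternative 2 | tetra-O-benzyl bis-5,5-nortrachelogenin di-O-acetate | COc1cc(C[C@]2(OC(C)=O)C(=O)OC[C@H]2Cc2cc(OC)c(OCc3ccccc3)c(-c3cc(C[C@@H]4COC(=O)[C@@]4(OC(C)=O)Cc4ccc(OCc5ccccc5)c(OC)c4)cc(OC)c3OCc3ccccc3)c2)ccc1OCc1ccccc1
A4 | alternative 2 | bis(3-acetyl lactone), acetyl in place of each C3 hydroxyl | COc1cc(C[C@]2(C(C)=O)C(=O)OC[C@H]2Cc2cc(OC)c(OCc3ccccc3)c(-c3cc(C[C@@H]4COC(=O)[C@@]4(C(C)=O)Cc4ccc(OCc5ccccc5)c(OC)c4)cc(OC)c3OCc3ccccc3)c2)ccc1OCc1ccccc1
A5 | alternative 3 | tetramethyl bis[(2R,3S)-3-(arylmethyl)malate] on the biaryl core | COC(=O)[C@H](O)[C@@H](C(=O)OC)Cc1cc(OC)c(OCc2ccccc2)c(c1)-c1cc(C[C@H](C(=O)OC)[C@@H](O)C(=O)OC)cc(OC)c1OCc1ccccc1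
A6 | alternative 3 | dimethyl (R)-malate | COC(=O)C[C@@H](O)C(=O)OC
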